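**Retrosynthetic overview**
1. Ring B with C11–C14 is bought as (+)-3-carene 1; its enedione 2 gives the regiodefined silyl enol ether 3, so only ring A has to be built.
2. Ring A: a [4+2] cycloaddition (oxa-Diels–Alder) of 3 with ethyl vinyl ketone 4 forges the C10 quaternary centre (cycloadduct 5); ketal cleavage (6) and aldol closure give enone 7.
3. Epoxide 8 and the cyclopropane are opened together by acid (via 9) to 10, which installs 4α-OH, 11-OH and the 6-en-8-one in one step; reduction gives triol 11.
4. Side chain: (S)-N,N-dimethyllactamide 12 → furyl ketone 13 → chelation-controlled diol 14 → acetonide 15 → acid 16 (furan as latent CO2H).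
5. Last disconnection is the C3 ester: 11 + 16 (via 17) → 18, then acetonide removal to target 19.

Assumption: eudesmane numbering is used for the core from compound 5 on (C3 ester carbon, C4 carbinol, C5/C10 ring fusion, C8 ketone, C11 side-chain carbinol; β = face of the C10 methyl), and (+)-3-carene is taken as (1S,6R).

**Route**

Step 1
Reactants: 1 (+)-3-carene
Product: 2 (1S,6R)-3,7,7-trimethylbicyclo[4.1.0]hept-3-ene-2,5-dione
Conditions: CrO3 (10 mol%), t-BuOOH (70% aq., 8 equiv), CH2Cl2, rt
Reagents that add atoms: tert-butyl hydroperoxide, CC(C)(C)OO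
Why: Chromium-catalysed allylic oxidation turns both doubly activated (allylic and cyclopropylcarbinyl) methylenes beside the trisubstituted alkene into ketones and leaves the two ring-fusion stereocentres untouched.

Step 2
Reactants: 2 (1S,6R)-3,7,7-trimethylbicyclo[4.1.0]hept-3-ene-2,5-dione
Product: 3 (1R,6S)-4,7,7-trimethyl-5-(triethylsilyloxy)bicyclo[4.1.0]hept-4-en-2-one
Conditions: Et3SiH (1.1 equiv), RhCl(PPh3)3 (1 mol%), PhH, 50 °C
Reagents that add atoms: triethylsilane, CC[SiH](CC)CC
Why: Rhodium-catalysed 1,4-hydrosilylation delivers hydride to the unsubstituted β-carbon of the enedione and silicon to the oxygen of the methyl-flanked carbonyl, so the tetrasubstituted silyl enol ether forms regioselectively and the other ketone stays free.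

Step 3
Reactants: 3 (1R,6S)-4,7,7-trimethyl-5-(triethylsilyloxy)bicyclo[4.1.0]hept-4-en-2-one; 4 ethyl vinyl ketone
Product: 7 (6αH,7αH)-6,11-cycloeudesm-4-ene-3,8-dione, via dihydropyran cycloadduct 5 (not isolated), via 1,5-diketone 6 (not isolated)
Conditions: 4 (3 equiv), BHT (cat.), PhMe, 120 °C, sealed tube; then KOH (0.5 equiv), MeOH–H2O, 60 °C
Reagents that add atoms: none
Why: An inverse-electron-demand oxa-Diels–Alder ([4+2]) cycloaddition of the electron-rich enol ether with s-cis ethyl vinyl ketone occurs on the face opposite the gem-dimethylcyclopropane and so sets the C10 quaternary centre as (R), after which base cleaves the silyl ketal to the 1,5-diketone and closes ring A by aldol condensation.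

Step 4
Reactants: 7 (6αH,7αH)-6,11-cycloeudesm-4-ene-3,8-dione
Product: 8 4α,5α-epoxy-(6αH,7αH)-6,11-cycloeudesmane-3,8-dione
Conditions: H2O2 (30% aq.), NaOH (0.3 equiv), MeOH, 0 °C → rt
Reagents that add atoms: hydrogen peroxide, OO
Why: Weitz–Scheffer nucleophilic epoxidation, in which hydroperoxide adds to C5 from the α face, away from the angular methyl and the β-fused dimethylcyclopropane, and the enolate closes the 4α,5α-epoxide.

Step 5
Reactants: 8 4α,5α-epoxy-(6αH,7αH)-6,11-cycloeudesmane-3,8-dione
Product: 10 4α,11-dihydroxy-5αH-eudesm-6-ene-3,8-dione, via β,γ-unsaturated ketone 9 (not isolated)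
Conditions: HClO4 (0.1 M), THF–H2O (3:1), 0 → 40 °C
Reagents that add atoms: water, O
Why: Acid opens the epoxide at C5 to a cyclopropylcarbinyl cation that collapses by cleavage of the C6–C11 bond (cyclopropylcarbinyl–homoallyl rearrangement), water traps the tertiary C11 cation, and the β,γ-enone then moves into conjugation by acid-catalysed enolisation with protonation of C5 from the α face, giving the trans-decalin.

Step 6
Reactants: 10 4α,11-dihydroxy-5αH-eudesm-6-ene-3,8-dione
Product: 11 3β,4α,11-trihydroxy-5αH-eudesm-6-en-8-one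
Conditions: NaBH4, MeOH–CH2Cl2 (1:1), −78 °C
Reagents that add atoms: none
Why: Chemoselective borohydride reduction of the saturated α-hydroxy ketone in the presence of the conjugated enone at low temperature, with axial hydride attack from the α face (anti to the axial 4β-methyl) giving the equatorial 3β-alcohol.

Step 7
Reactants: 12 (S)-2-hydroxy-N,N-dimethylpropanamide
Product: 13 (S)-1-(furan-2-yl)-2-hydroxypropan-1-one
Conditions: furan (2.4 equiv), n-BuLi (2.2 equiv), THF, 0 °C; then 12, −78 → 0 °C; then H2O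
Reagents that add atoms: 2-furyllithium, [Li]c1ccco1 (made in the flask from furan, c1ccoc1, and n-butyllithium, [Li]CCCC)
Why: Acyl substitution of an amide by an organolithium, in which the first equivalent deprotonates the hydroxyl and the second adds to give a chelated tetrahedral dianion that survives until work-up, so the ketone forms once and the lactate stereocentre is not enolised.

Step 8
Reactants: 13 (S)-1-(furan-2-yl)-2-hydroxypropan-1-one
Product: 14 (2S,3S)-2-(furan-2-yl)butane-2,3-diol
Conditions: MeMgBr (2.5 equiv), THF, −78 → −20 °C; then H2O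
Reagents that add atoms: methylmagnesium bromide, C[Mg]Br
Why: Cram-chelate (cyclic model) Grignard addition, in which the magnesium alkoxide and the ketone oxygen form a five-membered chelate and the methyl attacks the face opposite the C3 methyl, setting the tertiary carbinol as (2S).

Step 9
Reactants: 14 (2S,3S)-2-(furan-2-yl)butane-2,3-diol
Product: 15 (4S,5S)-4-(furan-2-yl)-2,2,4,5-tetramethyl-1,3-dioxolane
Conditions: Me2C(OMe)2, PPTS (cat.), CH2Cl2, rt
Reagents that add atoms: 2,2-dimethoxypropane, COC(C)(C)OC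
Why: Acid-catalysed transketalisation protects the 1,2-diol as its isopropylidene ketal without touching either stereocentre.

Step 10
Reactants: 15 (4S,5S)-4-(furan-2-yl)-2,2,4,5-tetramethyl-1,3-dioxolane
Product: 16 (4S,5S)-2,2,4,5-tetramethyl-1,3-dioxolane-4-carboxylic acid
Conditions: RuCl3 (2 mol%), NaIO4 (8 equiv), CCl4–MeCN–H2O, rt
Reagents that add atoms: sodium periodate, [Na+].[O-]I(=O)(=O)=O; water, O
Why: Oxidative degradation of the electron-rich furan by catalytic RuO4 unmasks the carboxylic acid at the quaternary carbon, which cannot epimerise.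

Step 11
Reactants: 16 (4S,5S)-2,2,4,5-tetramethyl-1,3-dioxolane-4-carboxylic acid; 11 3β,4α,11-trihydroxy-5αH-eudesm-6-en-8-one
Product: 18 acetonide-protected ester (3β-O-acyl derivative of 11), via mixed anhydride 17 (not isolated)
Conditions: 2,4,6-Cl3C6H2COCl, Et3N, THF, rt; then 11, DMAP, PhMe, 50 °C
Reagents that add atoms: none
Why: Yamaguchi esterification acylates the only secondary hydroxyl (C3) and leaves the two tertiary carbinols alone, with no change at any stereocentre.

Step 12
Reactants: 18 acetonide-protected ester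
Product: 19 target, 3β-[(2S,3S)-2,3-dihydroxy-2-methylbutanoyloxy]-4α,11-dihydroxy-5αH-eudesm-6-en-8-one
Conditions: TFA–H2O (4:1), 0 °C
Reagents that add atoms: none
Why: Acid hydrolysis of the isopropylidene ketal frees the side-chain diol under conditions short and cold enough for the ester and the tertiary alcohols to survive.

**Compound list**
1 | (+)-3-carene, (1S,6R)-3,7,7-trimethylbicyclo[4.1.0]hept-3-ene | CC1=CC[C@@H]2[C@H](C1)C2(C)C | starting material
2 | (1S,6R)-3,7,7-trimethylbicyclo[4.1.0]hept-3-ene-2,5-dione | CC1=CC(=O)[C@@H]2[C@H](C1=O)C2(C)C | intermediate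
3 | (1R,6S)-4,7,7-trimethyl-5-(triethylsilyloxy)bicyclo[4.1.0]hept-4-en-2-one | CC1=C(O[Si](CC)(CC)CC)[C@H]2[C@@H](C(=O)C1)C2(C)C | intermediate
4 | ethyl vinyl ketone (pent-1-en-3-one) | CCC(=O)C=C | starting material
5 | dihydropyran cycloadduct: O–C3(Et)=C2–C1–C10–C5 ring cis-fused to ring B, new C10–C1 and C5–O bonds on the α face, 10β-methyl, 5β-OSiEt3, cyclopropane on the β face | CCC1=CC[C@]2(C)CC(=O)[C@@H]3[C@@H](C3(C)C)[C@]2(O[Si](CC)(CC)CC)O1 | intermediate
6 | (1S,3R,6R)-3,7,7-trimethyl-3-(3-oxopentyl)bicyclo[4.1.0]heptane-2,5-dione | CCC(=O)CC[C@]1(C)CC(=O)[C@@H]2[C@H](C1=O)C2(C)C | intermediate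
7 | (6αH,7αH)-6,11-cycloeudesm-4-ene-3,8-dione (10β-methyl, cyclopropane β) | CC1=C2[C@H]3[C@@H](C(=O)C[C@@]2(C)CCC1=O)C3(C)C | intermediate
8 | 4α,5α-epoxy-(6αH,7αH)-6,11-cycloeudesmane-3,8-dione | C[C@]12O[C@]13[C@H]4[C@@H](C(=O)C[C@@]3(C)CCC2=O)C4(C)C | intermediate
9 | 4α,11-dihydroxy-7αH-eudesm-5-ene-3,8-dione | CC(C)(O)[C@H]1C=C2[C@](C)(O)C(=O)CC[C@]2(C)CC1=O | intermediate
10 | 4α,11-dihydroxy-5αH-eudesm-6-ene-3,8-dione | O=C1CC[C@]2(C)CC(=O)C(C(C)(C)O)=C[C@H]2[C@]1(C)O | intermediate
11 | 3β,4α,11-trihydroxy-5αH-eudesm-6-en-8-one | O[C@H]1CC[C@]2(C)CC(=O)C(C(C)(C)O)=C[C@H]2[C@]1(C)O | intermediate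
12 | (S)-2-hydroxy-N,N-dimethylpropanamide ((S)-N,N-dimethyllactamide) | C[C@H](O)C(=O)N(C)C | starting material
13 | (S)-1-(furan-2-yl)-2-hydroxypropan-1-one | C[C@H](O)C(=O)c1ccco1 | intermediate
14 | (2S,3S)-2-(furan-2-yl)butane-2,3-diol | C[C@H](O)[C@](C)(O)c1ccco1 | intermediate
15 | (4S,5S)-4-(furan-2-yl)-2,2,4,5-tetramethyl-1,3-dioxolane | C[C@@H]1OC(C)(C)O[C@]1(C)c1ccco1 | intermediate
16 | (4S,5S)-2,2,4,5-tetramethyl-1,3-dioxolane-4-carboxylic acid | C[C@@H]1OC(C)(C)O[C@]1(C)C(=O)O | intermediate
17 | mixed anhydride of 16 with 2,4,6-trichlorobenzoic acid | C[C@@H]1OC(C)(C)O[C@]1(C)C(=O)OC(=O)c1c(Cl)cc(Cl)cc1Cl | intermediate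
18 | 3β-[(4S,5S)-2,2,4,5-tetramethyl-1,3-dioxolane-4-carbonyloxy]-4α,11-dihydroxy-5αH-eudesm-6-en-8-one | C[C@@H]1OC(C)(C)O[C@]1(C)C(=O)O[C@H]2CC[C@]3(C)CC(=O)C(C(C)(C)O)=C[C@H]3[C@]2(C)O | intermediate
19 | 3β-[(2S,3S)-2,3-dihydroxy-2-methylbutanoyloxy]-4α,11-dihydroxy-5αH-eudesm-6-en-8-one, (3S,4S,5R,10R) | C[C@H](O)[C@](C)(O)C(=O)O[C@H]1CC[C@]2(C)CC(=O)C(C(C)(C)O)=C[C@H]2[C@]1(C)O | target

**Count and risks**
Total steps: 12. Longest linear sequence: 8 steps (steps 1–6, 11 and 12); the acid branch (steps 7–10) joins at step 11.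

The three steps most likely to fail:

Step 3. The thermal oxa-Diels–Alder of a hindered tetrasubstituted silyl enol ether with a ketone heterodiene may be slow, and ethyl vinyl ketone can polymerise or the cyclopropyl ketone can rearrange on heating. The fallback sets out from 3 and comes back at 7. It gives up the cycloaddition and makes the same C10–C1 bond by a TiCl4-promoted Mukaiyama–Michael addition of 3 to 4 (CH2Cl2, −78 °C). Aqueous work-up then gives the 1,5-diketone 6 as an isolated compound, and KOH in MeOH closes ring A to 7. This detour needs no compound beyond the list (F0).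

Step 4. The enone is tetrasubstituted and flanked by a cyclopropane, so nucleophilic epoxidation may be slow or give the wrong face.

Step 12. Aqueous acid strong enough to open an acetonide next to an ester carbonyl may dehydrate the tertiary allylic 11-alcohol. The fallback sets out from 14 (with 11) and comes back at 19, and it changes the protecting group so that the last step is a fluoride desilylation. Diol 14 with Et3SiOTf and 2,6-lutidine gives (2S,3S)-2-(furan-2-yl)-2,3-bis(triethylsilyloxy)butane F1. RuCl3/NaIO4 gives (2S,3S)-2-methyl-2,3-bis(triethylsilyloxy)butanoic acid F2. Yamaguchi activation gives its 2,4,6-trichlorobenzoic mixed anhydride F3, which acylates 11 to the bis(triethylsilyl)-protected ester F4. HF·pyridine (THF, 0 °C) then frees both hydroxyls and gives 19.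

**Further compounds**
F0 | step 3 | none | none
F1 | step 12 | (2S,3S)-2-(furan-2-yl)-2,3-bis(triethylsilyloxy)butane | C[C@H](O[Si](CC)(CC)CC)[C@](C)(O[Si](CC)(CC)CC)c1ccco1
F2 | step 12 | (2S,3S)-2-methyl-2,3-bis(triethylsilyloxy)butanoic acid | C[C@H](O[Si](CC)(CC)CC)[C@](C)(O[Si](CC)(CC)CC)C(=O)O
F3 | step 12 | mixed anhydride of F2 with 2,4,6-trichlorobenzoic acid | C[C@H](O[Si](CC)(CC)CC)[C@](C)(O[Si](CC)(CC)CC)C(=O)OC(=O)c1c(Cl)cc(Cl)cc1Cl
F4 | step 12 | 3β-[(2S,3S)-2-methyl-2,3-bis(triethylsilyloxy)butanoyloxy]-4α,11-dihydroxy-5αH-eudesm-6-en-8-one | C[C@H](O[Si](CC)(CC)CC)[C@](C)(O[Si](CC)(CC)CC)C(=O)O[C@H]1CC[C@]2(C)CC(=O)C(C(C)(C)O)=C[C@H]2[C@]1(C)O
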